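Which move at 80 min gains the most ring in the green flask, and by how much?

| setting | green | amber | flask |
|---|---|---|---|
| substrate | 0.036 M | 0.036 M | 0.036 M |
| temperature | 0 °C | −15 °C | 0 °C |
| remark | the very flask that is asked about, followed so far | run made earlier |  |
| time |  |  | 80 min |

| run | time / min | ring / % | substrate / % |
|---|---|---|---|
| green | 15.0 | 11.6 | 0 |
| green | 30.0 | 11.6 | 0 |
| green | 50.0 | 11.7 | 1.0 |
| green | 60.0 | 11.2 | 0 |
| amber | 30.0 | 1.5 | 0.4 |
| amber | 60.0 | 1.8 | 0 |
| amber | 120 | 1.1 | 0 |

(standard deviation of a reading: 0.5 percentage points)

- percent here means substrate units held: one open dimer or side product counts as two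
- ring that was removed still counts
- the numbers in the tables scatter by 0.5 percentage points (one standard deviation)
- reactions considered so far: 2 substrate -> open dimer; substrate -> ring; ring <-> isomer of the product; substrate + ring -> side product
- additions bring no volume worth counting

- south-west: change nothing and wait 40 min more
- north-west: at 80 min raise the temperature by 15 K, then wait 40 min
- south: at 80 min take out 90% of the ring then present, then wait 40 min
- east: at 80 min add substrate, 50.0% of the amount charged, then wait 40 min

- ring, in percent of the substrate first charged, at 80 min
- what to do for the largest gain in ring; "none" if nothing gains more than 2 percentage points (south-west / north-west / south / east / none)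
- ring present, with what was taken out counted in, in percent of the substrate first charged, after south-west
- ring present, with what was taken out counted in, in percent of the substrate first charged, after north-west

Substrate reads 0% in the green flask at 15.0 min and 0% in the amber run at 60.0 min. Its balance therefore reads: charge = ring + rest, where the rest (isomer, open dimer, side product) goes unmeasured. The ring stays flat in each run within the scatter of 0.5 percentage points, so we compare two amounts, the green plateau and the amber plateau, each a mean of readings. Their ratio, a reading that carries the scatter, is the plateau factor, the resting ring at the warmer temperature over that at the colder: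

f = c(ring, green) / c(ring, amber) = 11.5% / 1.47% = 7.86

Ring ⇌ isomer is the one listed step with a way back. We therefore read the plateaus as thermodynamic control and let f move the ratio of ring to isomer per 15 K. If the green rest of 88.5% were isomer throughout:

c(ring)/c(isomer) after warming = f × 11.5% / 88.5% = 1.02, so ring = 50.6%

Open dimer and side product in the rest lower this figure, but we still commit to north-west, with ring at about 11.5% at 80 min.

The forecast gives 11.5% now, 11.5% after waiting, 11.3% after north-west, and east as best. Warming, it says, “only speeds the slow or already settled ring–isomer exchange”. Here our reckoning parts from it.

The flask gives 11.5% at 80 min, 11.5% after waiting and 44.2% after north-west, so north-west gains most, 33 points. The isomer in the flask holds 63.7% at 80.0 min. Multiplying the ratio of ring to isomer there by f gives 1.42, and at that ratio ring and isomer together share out to: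

c(ring) = (11.5% + 63.7%) × 1.42 / (1 + 1.42) = 44.1%

    2 substrate → open dimer (k = 0.0685 L mol⁻¹ s⁻¹, Ea = 44.0 kJ mol⁻¹)
    substrate → ring (k = 0.0188 s⁻¹, Ea = 71.0 kJ mol⁻¹)
    ring ⇌ isomer of the product (K = 5.52, k = 0.255 s⁻¹, Ea = 72.0 kJ mol⁻¹, ΔH = −90.0 kJ mol⁻¹)
    substrate + ring → side product (k = 0.561 L mol⁻¹ s⁻¹, Ea = 55.0 kJ mol⁻¹)
    (constants at 0 °C)

In the same flask run at −25 °C, the isomer holds 63.3%, and f, taken as a constant factor per 15 K across the temperature gap, gives a ring of 0.369%. The computed ring there is 0.296%.

The readings were generated by integration with constants of no real substance, and the scatter is random.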